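**Strategy**

The ten-membered carbocycle is closed last, at the sp3–sp2 junction between the ring methylene C9 and the methyl-bearing alkene carbon C10 of the (E)-C1=C10 double bond (germacrane numbering: C7 isopropenyl, C6 acetate, C4–C5 epoxide, C3 angelate). In the open-chain precursor both carbons are electrophiles, a primary alkyl iodide and a geometrically defined (E)-alkenyl iodide. An intramolecular nickel-catalysed reductive cross-electrophile coupling joins these like-polarity centres and gives the target in one operation, with epoxide, both esters, isopropenyl group and all five stereocentres in place. The precursor arises from a C5 enal by two catalyst-controlled allylborations, cross-metathesis/iododeboronation and Sharpless epoxidation.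

Key step: step 14

Remark on numbering: ring atoms are numbered C1 to C10 as above in all steps (C8 and C9 are the two ring CH2 groups between C7 and C10; C2 is the CH2 between C1 and C3).
Assumption: (E)-4-acetoxy-2-methylbut-2-enal (the industrial vitamin A C5 aldehyde, 11), 3-[(tert-butyldimethylsilyl)oxy]propanal (1) and both enantiomers of TRIP phosphoric acid are taken as commercially available.
Remark on facial sense: the sense of induction of the TRIP acids is taken from their allylborations of aryl and alkenyl aldehydes (R acid, Re-face attack); the Sharpless sense is taken by analogy with geraniol.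

**Step 1**
Reactants: 1 3-[(tert-butyldimethylsilyl)oxy]propanal; 2 ethyltriphenylphosphonium iodide
Product: 6 (Z)-tert-butyl[(4-iodopent-3-en-1-yl)oxy]dimethylsilane, via ethylidenetriphenylphosphorane 3 (not isolated), via (1-iodoethyl)triphenylphosphonium iodide 4 (not isolated), via (1-iodoethylidene)triphenylphosphorane 5 (not isolated)
Conditions: 2, n-BuLi, THF, 0 °C to rt; I2, −78 °C; NaN(SiMe3)2, −20 °C; then 1, −78 to −20 °C
Reagents that add atoms: iodine, [I][I]
Why: Stork–Zhao-type iodo-Wittig olefination, in which the non-stabilised α-iodo ylide 5 (made by iodination of 3 and deprotonation of 4) should react with 1 under kinetic control through the cis-oxaphosphetane to give the (Z)-2-iodoalkene with iodine cis to the chain, the geometry needed for a (Z)-allylboronate.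

**Step 2**
Reactants: 6 (Z)-tert-butyl[(4-iodopent-3-en-1-yl)oxy]dimethylsilane; 7 2-(chloromethyl)-4,4,5,5-tetramethyl-1,3,2-dioxaborolane
Product: 10 (Z)-tert-butyldimethyl{[4-methyl-5-(4,4,5,5-tetramethyl-1,3,2-dioxaborolan-2-yl)pent-3-en-1-yl]oxy}silane, via alkenyllithium 8 (not isolated), via lithium boronate complex 9 (not isolated)
Conditions: t-BuLi (2.1 equiv), Et2O, −78 °C; then 7, −78 °C to rt
Reagents that add atoms: none
Why: Iodine–lithium exchange proceeds with retention to the configurationally stable alkenyllithium 8, which adds to the chloromethylboronate, and complex 9 undergoes a Matteson-type 1,2-metallate shift that expels chloride and should give the allylic boronate with the alkene geometry intact (CH2B cis to the chain).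

**Step 3**
Reactants: 11 (2E)-3-methyl-4-oxobut-2-en-1-yl acetate; 12 2-allyl-4,4,5,5-tetramethyl-1,3,2-dioxaborolane
Product: 14 (2E,4S)-4-hydroxy-3-methylhepta-2,6-dien-1-yl acetate, via pinacol borate ester 13 (not isolated)
Conditions: (S)-TRIP phosphoric acid [(S)-3,3'-bis(2,4,6-triisopropylphenyl)-1,1'-binaphthyl-2,2'-diyl hydrogen phosphate] (5 mol %), 4 Å molecular sieves, toluene, −30 °C; aqueous NaHCO3
Reagents that add atoms: none
Why: Chiral phosphoric acid-catalysed allylboration through a closed chair transition state, in which the S acid is expected to direct the allyl group to the Si face of the enal and so set C3 as S; hydrolysis of borate 13 on work-up frees the alcohol.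

**Step 4**
Reactants: 14 (2E,4S)-4-hydroxy-3-methylhepta-2,6-dien-1-yl acetate; 15 4,4,5,5-tetramethyl-2-(prop-1-en-2-yl)-1,3,2-dioxaborolane
Product: 16 (2E,4S,6Z)-4-hydroxy-3-methyl-7-(4,4,5,5-tetramethyl-1,3,2-dioxaborolan-2-yl)octa-2,6-dien-1-yl acetate
Conditions: second-generation Hoveyda–Grubbs catalyst (5 mol %), 15 (3 equiv), CH2Cl2, 40 °C
Reagents that add atoms: none
Why: Olefin cross-metathesis of the monosubstituted alkene with the 1,1-disubstituted isopropenylboronate, in which the trisubstituted C4=C5 alkene is inert and the thermodynamically preferred product carries the chain trans to the bulky boronate (6Z); running it before acylation excludes ring-closing metathesis onto an angelate.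

**Step 5**
Reactants: 16 (2E,4S,6Z)-4-hydroxy-3-methyl-7-(4,4,5,5-tetramethyl-1,3,2-dioxaborolan-2-yl)octa-2,6-dien-1-yl acetate; 17 angelic acid [(2Z)-2-methylbut-2-enoic acid]
Product: 19 (2E,4S,6Z)-1-acetoxy-3-methyl-7-(4,4,5,5-tetramethyl-1,3,2-dioxaborolan-2-yl)octa-2,6-dien-4-yl (2Z)-2-methylbut-2-enoate, via angelic trichlorobenzoic anhydride 18 (not isolated)
Conditions: 17, 2,4,6-trichlorobenzoyl chloride, Et3N, toluene, rt; then 16, 70 °C
Reagents that add atoms: none
Why: Yamaguchi esterification through mixed anhydride 18 without a nucleophilic catalyst, conditions known to transfer the angeloyl group to secondary alcohols without Z to E isomerisation to the tiglate; C3 is not touched.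

**Step 6**
Reactants: 19 (2E,4S,6Z)-1-acetoxy-3-methyl-7-(4,4,5,5-tetramethyl-1,3,2-dioxaborolan-2-yl)octa-2,6-dien-4-yl (2Z)-2-methylbut-2-enoate
Product: 20 (2E,4S,6Z)-1-hydroxy-3-methyl-7-(4,4,5,5-tetramethyl-1,3,2-dioxaborolan-2-yl)octa-2,6-dien-4-yl (2Z)-2-methylbut-2-enoate
Conditions: K2CO3 (0.2 equiv), MeOH, 0 °C
Reagents that add atoms: none
Why: Mild methanolysis should cleave the unhindered primary acetate much faster than the α-branched conjugated secondary angelate, and the pinacol boronate is stable to carbonate.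

**Step 7**
Reactants: 20 (2E,4S,6Z)-1-hydroxy-3-methyl-7-(4,4,5,5-tetramethyl-1,3,2-dioxaborolan-2-yl)octa-2,6-dien-4-yl (2Z)-2-methylbut-2-enoate
Product: 22 (2E,4S,6E)-1-hydroxy-7-iodo-3-methylocta-2,6-dien-4-yl (2Z)-2-methylbut-2-enoate, via sodium hydroxyboronate 21 (not isolated)
Conditions: NaOH (3 M aq, 3 equiv), THF, 0 °C, 10 min; I2, 0 °C; Na2S2O3 quench
Reagents that add atoms: iodine, [I][I]
Why: Iododeboronation, in which hydroxide forms boronate 21 and iodine replaces boron at the ipso carbon with retention, so the (6Z)-boronate should give the (E)-alkenyl iodide with iodine trans to the chain; the short cold exposure should spare the hindered angelate.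

**Step 8**
Reactants: 22 (2E,4S,6E)-1-hydroxy-7-iodo-3-methylocta-2,6-dien-4-yl (2Z)-2-methylbut-2-enoate
Product: 23 (1S,3E)-1-[(2R,3R)-3-(hydroxymethyl)-2-methyloxiran-2-yl]-4-iodopent-3-en-1-yl (2Z)-2-methylbut-2-enoate
Conditions: Ti(OiPr)4, D-(−)-diisopropyl tartrate, t-BuOOH, 4 Å molecular sieves, CH2Cl2, −20 °C
Reagents that add atoms: tert-butyl hydroperoxide, CC(C)(C)OO
Why: Katsuki–Sharpless asymmetric epoxidation of the primary 3,3-disubstituted allylic alcohol under reagent control: the D-(−)-tartrate delivers oxygen to the face opposite to the one that gives (2S,3S)-epoxygeraniol with L-(+)-tartrate, so the trans (4R,5R)-epoxide is expected, and only the titanium-bound allylic alkene reacts.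

**Step 9**
Reactants: 23 (1S,3E)-1-[(2R,3R)-3-(hydroxymethyl)-2-methyloxiran-2-yl]-4-iodopent-3-en-1-yl (2Z)-2-methylbut-2-enoate
Product: 24 (1S,3E)-1-[(2R,3S)-3-formyl-2-methyloxiran-2-yl]-4-iodopent-3-en-1-yl (2Z)-2-methylbut-2-enoate
Conditions: Dess–Martin periodinane, NaHCO3, CH2Cl2, 0 °C to rt
Reagents that add atoms: none
Why: Buffered Dess–Martin oxidation should give the sensitive α,β-epoxy aldehyde without epimerisation or epoxide opening (the descriptor at C5 becomes S only because the formyl group now outranks C4).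

**Step 10**
Reactants: 24 (1S,3E)-1-[(2R,3S)-3-formyl-2-methyloxiran-2-yl]-4-iodopent-3-en-1-yl (2Z)-2-methylbut-2-enoate; 10 (Z)-tert-butyldimethyl{[4-methyl-5-(4,4,5,5-tetramethyl-1,3,2-dioxaborolan-2-yl)pent-3-en-1-yl]oxy}silane
Product: 26 (1S,3E)-1-{(2R,3R)-3-[(1R,2S)-2-{2-[(tert-butyldimethylsilyl)oxy]ethyl}-1-hydroxy-3-methylbut-3-en-1-yl]-2-methyloxiran-2-yl}-4-iodopent-3-en-1-yl (2Z)-2-methylbut-2-enoate, via pinacol borate ester 25 (not isolated)
Conditions: 10 (1.5 equiv), (R)-TRIP phosphoric acid (10 mol %), 4 Å molecular sieves, toluene, −30 to 0 °C; aqueous NaHCO3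
Reagents that add atoms: none
Why: Allylboration through a Zimmerman–Traxler chair, in which the axial (Z)-γ-substituent of 10 gives the 6,7-syn relationship (crotylation sense) and Re-face attack on the aldehyde is favoured both by the R acid and by the Cornforth preference of the epoxy aldehyde (approach anti to the epoxide C–O, past the α-hydrogen), so C6 (R) and C7 (S) should be set in a matched case together with the isopropenyl group.

**Step 11**
Reactants: 26 (1S,3E)-1-{(2R,3R)-3-[(1R,2S)-2-{2-[(tert-butyldimethylsilyl)oxy]ethyl}-1-hydroxy-3-methylbut-3-en-1-yl]-2-methyloxiran-2-yl}-4-iodopent-3-en-1-yl (2Z)-2-methylbut-2-enoate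
Product: 27 (1S,3E)-1-{(2R,3R)-3-[(1R,2S)-1-acetoxy-2-{2-[(tert-butyldimethylsilyl)oxy]ethyl}-3-methylbut-3-en-1-yl]-2-methyloxiran-2-yl}-4-iodopent-3-en-1-yl (2Z)-2-methylbut-2-enoate
Conditions: Ac2O, pyridine, DMAP (cat.), CH2Cl2, 0 °C to rt
Reagents that add atoms: acetic anhydride, CC(=O)OC(C)=O
Why: Standard DMAP-catalysed acetylation of the secondary alcohol, which affects no stereocentre and, done at once, prevents Payne-type epoxide migration.

**Step 12**
Reactants: 27 (1S,3E)-1-{(2R,3R)-3-[(1R,2S)-1-acetoxy-2-{2-[(tert-butyldimethylsilyl)oxy]ethyl}-3-methylbut-3-en-1-yl]-2-methyloxiran-2-yl}-4-iodopent-3-en-1-yl (2Z)-2-methylbut-2-enoate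
Product: 28 (1S,3E)-1-{(2R,3R)-3-[(1R,2S)-1-acetoxy-2-(2-hydroxyethyl)-3-methylbut-3-en-1-yl]-2-methyloxiran-2-yl}-4-iodopent-3-en-1-yl (2Z)-2-methylbut-2-enoate
Conditions: HF·pyridine, pyridine, THF, 0 °C to rt
Reagents that add atoms: none
Why: Pyridine-buffered fluoride cleavage of the primary silyl ether, to which esters, epoxide and iodoalkene should be stable.

**Step 13**
Reactants: 28 (1S,3E)-1-{(2R,3R)-3-[(1R,2S)-1-acetoxy-2-(2-hydroxyethyl)-3-methylbut-3-en-1-yl]-2-methyloxiran-2-yl}-4-iodopent-3-en-1-yl (2Z)-2-methylbut-2-enoate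
Product: 29 (1S,3E)-1-{(2R,3R)-3-[(1R,2S)-1-acetoxy-2-(2-iodoethyl)-3-methylbut-3-en-1-yl]-2-methyloxiran-2-yl}-4-iodopent-3-en-1-yl (2Z)-2-methylbut-2-enoate
Conditions: I2, PPh3, imidazole, CH2Cl2, 0 °C
Reagents that add atoms: iodine, [I][I]
Why: Appel-type iodination of the primary alcohol by SN2 displacement of the alkoxyphosphonium ion, conditions routinely used on epoxy alcohols and inert towards the alkenyl iodide.

**Step 14**
Reactants: 29 (1S,3E)-1-{(2R,3R)-3-[(1R,2S)-1-acetoxy-2-(2-iodoethyl)-3-methylbut-3-en-1-yl]-2-methyloxiran-2-yl}-4-iodopent-3-en-1-yl (2Z)-2-methylbut-2-enoate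
Product: 30 (1(10)E,3S,4R,5R,6R,7S)-6-acetoxy-4,5-epoxygermacra-1(10),11-dien-3-yl (2Z)-2-methylbut-2-enoate (CNP0400048.2)
Conditions: NiI2 (30 mol %), 4,4'-di-tert-butyl-2,2'-bipyridine (30 mol %), Mn powder (4 equiv), pyridine (20 mol %), DMA, 30 °C, 29 added by syringe pump over 12 h (final 2 mM)
Reagents that add atoms: none
Why: Nickel-catalysed reductive cross-electrophile coupling: zerovalent nickel–bipyridine inserts into the alkenyl C10–I bond with retention, monovalent nickel abstracts iodine from C9 to give a primary radical, and capture of this radical at the alkenylnickel centre followed by reductive elimination from trivalent nickel forms the C9–C10 bond while manganese returns nickel to the low-valent state. The closest known reaction type is the intermolecular nickel/bipyridine coupling of alkenyl halides with primary alkyl halides under a metal reductant, here run intramolecularly. The ten-membered carbocycle is closed as a macrocyclisation by C(sp3)–C(sp2) reductive elimination from an eleven-membered nickelacycle, not by an exo or endo attack on a π bond. No stereocentre is formed; the E geometry of C1=C10 is carried over from the alkenyl iodide because σ-alkenylnickel species do not isomerise, and C3 to C7 are remote from the reacting centres. The step needs cyclisation to win over oligomerisation and hydrodehalogenation: the two iodides are activated by different mechanisms (two-electron insertion at sp2 carbon, atom abstraction at sp3 carbon), slow addition keeps the free substrate concentration low, and the trans-epoxide, the E-alkene and the vicinal branching at C6/C7 restrict the chain to folded conformations. Esters, epoxide and the isopropenyl alkene should be inert to these neutral conditions, and neither 4-exo nor 5-endo radical closure onto the isopropenyl group can compete.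

**Compound list**

1 | 3-[(tert-butyldimethylsilyl)oxy]propanal | O=CCCO[Si](C)(C)C(C)(C)C | starting material
2 | ethyltriphenylphosphonium iodide | CC[P+](c1ccccc1)(c1ccccc1)c1ccccc1.[I-] | starting material
3 | ethylidenetriphenylphosphorane | CC=P(c1ccccc1)(c1ccccc1)c1ccccc1 | intermediate
4 | (1-iodoethyl)triphenylphosphonium iodide | CC(I)[P+](c1ccccc1)(c1ccccc1)c1ccccc1.[I-] | intermediate
5 | (1-iodoethylidene)triphenylphosphorane | CC(I)=P(c1ccccc1)(c1ccccc1)c1ccccc1 | intermediate
6 | (Z)-tert-butyl[(4-iodopent-3-en-1-yl)oxy]dimethylsilane (iodine cis to the chain) | C/C(I)=C/CCO[Si](C)(C)C(C)(C)C | intermediate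
7 | 2-(chloromethyl)-4,4,5,5-tetramethyl-1,3,2-dioxaborolane | ClCB1OC(C)(C)C(C)(C)O1 | starting material
8 | (2E)-5-[(tert-butyldimethylsilyl)oxy]pent-2-en-2-yllithium (lithium cis to the chain) | C/C([Li])=C/CCO[Si](C)(C)C(C)(C)C | intermediate
9 | lithium [(2E)-5-[(tert-butyldimethylsilyl)oxy]pent-2-en-2-yl](chloromethyl)(2,3-dimethylbutane-2,3-diolato)borate | C/C(=C/CCO[Si](C)(C)C(C)(C)C)[B-]1(CCl)OC(C)(C)C(C)(C)O1.[Li+] | intermediate
10 | (Z)-tert-butyldimethyl{[4-methyl-5-(4,4,5,5-tetramethyl-1,3,2-dioxaborolan-2-yl)pent-3-en-1-yl]oxy}silane (CH2B cis to the chain) | CC(C)(C)[Si](C)(C)OCC/C=C(/C)CB1OC(C)(C)C(C)(C)O1 | intermediate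
11 | (2E)-3-methyl-4-oxobut-2-en-1-yl acetate [(E)-4-acetoxy-2-methylbut-2-enal] | CC(=O)OC/C=C(\C)C=O | starting material
12 | 2-allyl-4,4,5,5-tetramethyl-1,3,2-dioxaborolane | C=CCB1OC(C)(C)C(C)(C)O1 | starting material
13 | (2E,4S)-3-methyl-4-[(4,4,5,5-tetramethyl-1,3,2-dioxaborolan-2-yl)oxy]hepta-2,6-dien-1-yl acetate | C=CC[C@H](OB1OC(C)(C)C(C)(C)O1)/C(C)=C/COC(C)=O | intermediate
14 | (2E,4S)-4-hydroxy-3-methylhepta-2,6-dien-1-yl acetate | C=CC[C@H](O)/C(C)=C/COC(C)=O | intermediate
15 | 4,4,5,5-tetramethyl-2-(prop-1-en-2-yl)-1,3,2-dioxaborolane | C=C(C)B1OC(C)(C)C(C)(C)O1 | starting material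
16 | (2E,4S,6Z)-4-hydroxy-3-methyl-7-(4,4,5,5-tetramethyl-1,3,2-dioxaborolan-2-yl)octa-2,6-dien-1-yl acetate (boron trans to the chain) | C/C(B1OC(C)(C)C(C)(C)O1)=C\C[C@H](O)/C(C)=C/COC(C)=O | intermediate
17 | angelic acid [(2Z)-2-methylbut-2-enoic acid] | C/C=C(/C)C(=O)O | starting material
18 | (2Z)-2-methylbut-2-enoic 2,4,6-trichlorobenzoic anhydride | C/C=C(/C)C(=O)OC(=O)c1c(Cl)cc(Cl)cc1Cl | intermediate
19 | (2E,4S,6Z)-1-acetoxy-3-methyl-7-(4,4,5,5-tetramethyl-1,3,2-dioxaborolan-2-yl)octa-2,6-dien-4-yl (2Z)-2-methylbut-2-enoate | C/C(B1OC(C)(C)C(C)(C)O1)=C\C[C@H](OC(=O)/C(C)=C\C)/C(C)=C/COC(C)=O | intermediate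
20 | (2E,4S,6Z)-1-hydroxy-3-methyl-7-(4,4,5,5-tetramethyl-1,3,2-dioxaborolan-2-yl)octa-2,6-dien-4-yl (2Z)-2-methylbut-2-enoate | C/C(B1OC(C)(C)C(C)(C)O1)=C\C[C@H](OC(=O)/C(C)=C\C)/C(C)=C/CO | intermediate
21 | sodium hydroxyboronate of 20 (hydroxide bound to boron) | C/C(=C\C[C@H](OC(=O)/C(C)=C\C)/C(C)=C/CO)[B-]1(O)OC(C)(C)C(C)(C)O1.[Na+] | intermediate
22 | (2E,4S,6E)-1-hydroxy-7-iodo-3-methylocta-2,6-dien-4-yl (2Z)-2-methylbut-2-enoate (iodine trans to the chain) | C/C(I)=C\C[C@H](OC(=O)/C(C)=C\C)/C(C)=C/CO | intermediate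
23 | (1S,3E)-1-[(2R,3R)-3-(hydroxymethyl)-2-methyloxiran-2-yl]-4-iodopent-3-en-1-yl (2Z)-2-methylbut-2-enoate | OC[C@@H]1[C@]([C@H](C/C=C(\C)I)OC(=O)/C(C)=C\C)(C)O1 | intermediate
24 | (1S,3E)-1-[(2R,3S)-3-formyl-2-methyloxiran-2-yl]-4-iodopent-3-en-1-yl (2Z)-2-methylbut-2-enoate | O=C[C@@H]1[C@]([C@H](C/C=C(\C)I)OC(=O)/C(C)=C\C)(C)O1 | intermediate
25 | pinacol borate ester of 26 (O–B at C6) | C=C(C)[C@H](CCO[Si](C)(C)C(C)(C)C)[C@H]([C@@H]1[C@]([C@H](C/C=C(\C)I)OC(=O)/C(C)=C\C)(C)O1)OB2OC(C)(C)C(C)(C)O2 | intermediate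
26 | (1S,3E)-1-{(2R,3R)-3-[(1R,2S)-2-{2-[(tert-butyldimethylsilyl)oxy]ethyl}-1-hydroxy-3-methylbut-3-en-1-yl]-2-methyloxiran-2-yl}-4-iodopent-3-en-1-yl (2Z)-2-methylbut-2-enoate | C=C(C)[C@H](CCO[Si](C)(C)C(C)(C)C)[C@H]([C@@H]1[C@]([C@H](C/C=C(\C)I)OC(=O)/C(C)=C\C)(C)O1)O | intermediate
27 | (1S,3E)-1-{(2R,3R)-3-[(1R,2S)-1-acetoxy-2-{2-[(tert-butyldimethylsilyl)oxy]ethyl}-3-methylbut-3-en-1-yl]-2-methyloxiran-2-yl}-4-iodopent-3-en-1-yl (2Z)-2-methylbut-2-enoate | C=C(C)[C@H](CCO[Si](C)(C)C(C)(C)C)[C@H]([C@@H]1[C@]([C@H](C/C=C(\C)I)OC(=O)/C(C)=C\C)(C)O1)OC(C)=O | intermediate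
28 | (1S,3E)-1-{(2R,3R)-3-[(1R,2S)-1-acetoxy-2-(2-hydroxyethyl)-3-methylbut-3-en-1-yl]-2-methyloxiran-2-yl}-4-iodopent-3-en-1-yl (2Z)-2-methylbut-2-enoate | C=C(C)[C@H](CCO)[C@H]([C@@H]1[C@]([C@H](C/C=C(\C)I)OC(=O)/C(C)=C\C)(C)O1)OC(C)=O | intermediate
29 | (1S,3E)-1-{(2R,3R)-3-[(1R,2S)-1-acetoxy-2-(2-iodoethyl)-3-methylbut-3-en-1-yl]-2-methyloxiran-2-yl}-4-iodopent-3-en-1-yl (2Z)-2-methylbut-2-enoate | C=C(C)[C@H](CCI)[C@H]([C@@H]1[C@]([C@H](C/C=C(\C)I)OC(=O)/C(C)=C\C)(C)O1)OC(C)=O | intermediate
30 | (1(10)E,3S,4R,5R,6R,7S)-6-acetoxy-4,5-epoxygermacra-1(10),11-dien-3-yl (2Z)-2-methylbut-2-enoate | C=C(C)[C@@H]1CC/C(C)=C/C[C@H](OC(=O)/C(C)=C\C)[C@@]2(C)O[C@@H]2[C@@H]1OC(C)=O | target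

**Step count and risks**

Total step count: 14. Longest linear sequence: 12 steps (steps 3 to 14, from 11).

Steps most likely to fail:

1. Step 14. Intermolecular coupling may outrun ring closure (oligomerisation), either carbon–iodine bond may be reduced to C–H, or metal iodides may open the epoxide. The fallback sets out from 29 and changes from a reductive radical coupling to a polar cross-coupling of a preformed organometallic. Zinc dust (activated with Me3SiCl and 1,2-dibromoethane) in DMA at 30 °C should insert selectively into the primary C–I bond and give the alkylzinc iodide F1, the alkenyl iodide being inert at this temperature. Slow addition of F1 to Pd2(dba)3 and tri(2-furyl)phosphine in THF/DMA at 40 °C under high dilution should then close the ring by an intramolecular Negishi coupling (zerovalent palladium insertion at C10, transmetalation from zinc, reductive elimination). This comes back to the route at 30.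

2. Step 10. The hindered trisubstituted allylboronate may react too slowly with the epoxy aldehyde, facial or syn selectivity may erode, or the acid may open the epoxide. The fallback sets out from 22 and moves the allylboration onto a simple enal, installing the epoxide afterwards under reagent control. Oxidation with MnO2 in CH2Cl2 gives the enal F2. (R)-TRIP-catalysed allylboration of F2 with 10 (a well-precedented substrate class) should give, through the borate ester F3, the dienol F4 with the same C6/C7 arrangement as in 26. Acetylation (Ac2O, pyridine, DMAP) gives the acetate F5. Shi epoxidation of the trisubstituted C4=C5 alkene (D-fructose-derived Shi ketone, KHSO5, K2CO3 buffer, Bu4NHSO4, MeCN/dimethoxymethane, 0 °C) should then give the (4R,5R)-epoxide. This requires the trisubstituted alkene to react faster than the isopropenyl group, and it comes back to the route at 27.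

3. Step 1. Iodination and deprotonation of the ylide may be incomplete, giving low conversion and non-iodinated alkene, and Z selectivity may be incomplete. The fallback sets out from 1 and replaces the iodo-Wittig reaction by a stepwise construction of the haloalkene. Corey–Fuchs dibromo-olefination (CBr4, PPh3, CH2Cl2, 0 °C) gives the 1,1-dibromoalkene F6. Palladium-catalysed trans-selective monomethylation (MeZnCl, PdCl2(DPEphos), THF, 0 °C to rt) replaces the bromine trans to the chain and should give the (Z)-2-bromoalkene F7. Bromine–lithium exchange (t-BuLi, Et2O, −78 °C) then gives the alkenyllithium 8, where the route is rejoined (8 to 9 to 10 as in step 2).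

**Further compounds**

F1 | step 14 | alkylzinc iodide of 29 (ZnI in place of the primary iodine at C9): [(3S,4R)-4-acetoxy-4-{(2R,3R)-3-[(1S,3E)-4-iodo-1-{[(2Z)-2-methylbut-2-enoyl]oxy}pent-3-en-1-yl]-3-methyloxiran-2-yl}-3-(prop-1-en-2-yl)butyl]zinc iodide | C=C(C)[C@H](CC[Zn]I)[C@H]([C@@H]1[C@]([C@H](C/C=C(\C)I)OC(=O)/C(C)=C\C)(C)O1)OC(C)=O
F2 | step 10 | (2E,4S,6E)-7-iodo-3-methyl-1-oxoocta-2,6-dien-4-yl (2Z)-2-methylbut-2-enoate | C/C(I)=C\C[C@H](OC(=O)/C(C)=C\C)/C(C)=C/C=O
F3 | step 10 | pinacol borate ester of F4 (O–B at C6) | C=C(C)[C@H](CCO[Si](C)(C)C(C)(C)C)[C@H](/C=C(\C)[C@H](C/C=C(\C)I)OC(=O)/C(C)=C\C)OB1OC(C)(C)C(C)(C)O1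
F4 | step 10 | (4E)-alkene analogue of 26 (C4=C5 double bond in place of the epoxide; C3, C6 and C7 arranged as in 26) | C=C(C)[C@H](CCO[Si](C)(C)C(C)(C)C)[C@H](/C=C(\C)[C@H](C/C=C(\C)I)OC(=O)/C(C)=C\C)O
F5 | step 10 | (4E)-alkene analogue of 27 (C4=C5 double bond in place of the epoxide) | C=C(C)[C@H](CCO[Si](C)(C)C(C)(C)C)[C@H](/C=C(\C)[C@H](C/C=C(\C)I)OC(=O)/C(C)=C\C)OC(C)=O
F6 | step 1 | tert-butyl[(4,4-dibromobut-3-en-1-yl)oxy]dimethylsilane | BrC(Br)=CCCO[Si](C)(C)C(C)(C)C
F7 | step 1 | (Z)-[(4-bromopent-3-en-1-yl)oxy](tert-butyl)dimethylsilane (bromine cis to the chain) | C/C(Br)=C/CCO[Si](C)(C)C(C)(C)C
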